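**Strategy**

The route rests on disconnecting C4–C5 and C9–C10 of the trans-decalin. Rings A and B hold an equatorial C3 oxygen, a C4 centre with axial CH3 and equatorial C18H2–O, and the angular C10 methyl, the exact imprint of an E-hydroxylated, epoxidised geranyl chain folded chair–chair. A Lewis acid therefore converts the acyclic (S,S)-epoxy olefin β-keto ester 11 (C18 as a bulky silyl ether) in one operation into bicyclic β-keto ester 12, closing both rings and fixing C4, C5 and C10 (C9 equilibrates). The C8 ketone and C9 ester of 12 then serve to install the 9α-oxygen, the C8 methyl and the spiro ether–lactone, whose C13 centre is set by catalyst-controlled epoxidation.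

Key step: step 7

**Remarks**

- Numbering: labdane numbering throughout (C1–C10 decalin, C11–C16 side chain, C17 on C8, C18 equatorial/α and C19 axial/β on C4, C20 on C10); α is the face opposite C20.
- Structure check: the target is (13S)-3β,18-diacetoxy-9α,13-epoxy-8α-methyl-labdan-15,16-olide (5α-H, 10β-CH3). Precursor 11 is the (2S,3S)-trans-oxirane with a 6E olefin, and 12 is 3β-OH, 4α-CH2OSi, 5α-H, 9β-CO2CH3, 10β-CH3. These are mutually consistent and consistent with L-(+)-tartrate in step 2, so no structure was changed.
- Precursor design: the tert-butyldiphenylsilyl ether at O18 and the methyl ester are kept. A bulky, weakly basic silyl ether is the O18 substituent least able to chelate the Lewis acid with the oxirane or to capture C4; an acyl group would do the latter.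
- Protecting groups: the hindered 3β-hydroxyl is carried free from step 7 on and every later reagent is chosen to tolerate it, so both acetates go on together in the last step.
- Assumption: the sense of induction of the vanadium–bishydroxamic acid epoxidation of 3-methylenealkan-1-ols was not assigned here; whichever ligand enantiomer delivers oxygen to the Re face of C13 is used (both derive from the enantiomeric trans-cyclohexane-1,2-diamines).

**Route**

Step 1
Reactants: 1 geranyl acetate
Product: 2 (2E,6E)-8-hydroxygeranyl acetate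
Conditions: SeO2 (cat.), t-BuOOH, salicylic acid (cat.), CH2Cl2, rt
Reagents that add atoms: tert-butyl hydroperoxide CC(C)(C)OO (oxygen relayed by selenium dioxide O=[Se]=O)
Why: Selenium dioxide allylic oxidation (ene reaction then [2,3]-sigmatropic shift, Riley type) should hydroxylate the E-methyl group of the electron-rich terminal olefin, while the olefin next to the acetate is deactivated and no stereocentre is formed.

Step 2
Reactants: 2 (2E,6E)-8-hydroxygeranyl acetate
Product: 3 (2E)-5-[(2S,3S)-3-(hydroxymethyl)-3-methyloxiran-2-yl]-3-methylpent-2-en-1-yl acetate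
Conditions: Ti(OiPr)4 (cat.), L-(+)-diethyl tartrate (cat.), t-BuOOH, 4 Å molecular sieves, CH2Cl2, −20 °C
Reagents that add atoms: tert-butyl hydroperoxide CC(C)(C)OO
Why: Sharpless asymmetric epoxidation acts only on the allylic alcohol olefin and, with the L-(+)-tartrate, should give the (2S,3S)-oxirane as it does for other (E)-2-methylalk-2-en-1-ols, which sets C3 and C4 by reagent control.

Step 3
Reactants: 3 epoxy alcohol; 4 tert-butyl(chloro)diphenylsilane
Product: 5 O18-tert-butyldiphenylsilyl epoxy acetate
Conditions: imidazole, DMF, 0 °C → rt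
Reagents that add atoms: none
Why: Imidazole-promoted silylation of the primary hydroxyl installs a bulky, weakly basic ether that will neither chelate the Lewis acid nor take part in the later oxirane opening, and no stereocentre is touched.

Step 4
Reactants: 5 silyl epoxy acetate
Product: 6 (2E)-5-[(2S,3S)-3-(silyloxymethyl)-3-methyloxiran-2-yl]-3-methylpent-2-en-1-ol
Conditions: K2CO3, MeOH, 0 °C
Reagents that add atoms: none
Why: Base-catalysed transesterification with methanol removes the allylic acetate under conditions that leave the oxirane and the silyl ether intact.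

Step 5
Reactants: 6 epoxy allylic alcohol
Product: 8 (2S,3S)-epoxy allylic bromide, via allylic mesylate 7 (not isolated)
Conditions: MsCl, Et3N, THF, −40 °C; then LiBr, THF, 0 °C
Reagents that add atoms: lithium bromide [Li+].[Br-]; methanesulfonyl chloride CS(=O)(=O)Cl (atoms stay in intermediate 7 only)
Why: Mesylation followed by Finkelstein-type SN2 displacement with bromide converts the primary allylic alcohol into the bromide without acid, so the oxirane survives and the E geometry is kept.

Step 6
Reactants: 8 epoxy allylic bromide; 9 methyl acetoacetate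
Product: 11 methyl (6E)-9-[(2S,3S)-3-(silyloxymethyl)-3-methyloxiran-2-yl]-7-methyl-3-oxonon-6-enoate, via acetoacetate dianion 10 (not isolated)
Conditions: NaH, THF, 0 °C; n-BuLi, 0 °C; then 8, 0 °C
Reagents that add atoms: none
Why: γ-Alkylation of the acetoacetate dianion occurs at its more basic terminal carbon, and the primary allylic bromide reacts by SN2 far faster than the trisubstituted oxirane, giving the cyclisation precursor with C7 attached to C6.

Step 7
Reactants: 11 epoxy olefin β-keto ester
Product: 12 bicyclic β-keto ester (trans-decalin; 3β-OH; 4α-CH2OSi; 4β-CH3; 5α-H; 10β-CH3; C8 ketone; 9β-CO2CH3)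
Conditions: SnCl4, CH2Cl2, −78 → −20 °C
Reagents that add atoms: none
Why: SnCl4 binds the oxirane oxygen and holds the β-keto ester as its tin enolate; the C4–O bond lengthens as the C5=C10 π bond attacks C4 from the side opposite to oxygen, and the tertiary C10 cation that develops is taken by the enol carbon C9, after which proton loss returns the β-keto ester. The closest known reaction type is the Lewis acid-promoted epoxy-olefin (polyene) cyclisation with a β-dicarbonyl terminator. Ring A closes in a 6-endo mode (attack at the distal, tertiary oxirane carbon and 6-endo-trig at the olefin) and ring B in a 6-endo-trig mode at C10 with the enol double bond inside the new ring, both through chairs. C3 keeps its configuration because its C–O bond is not broken and becomes the equatorial 3β-hydroxyl, C4 is inverted so that the E-CH2OSi group becomes equatorial C18 and the Z-methyl axial C19, C5 and C10 arise from anti addition across the E olefin in the chair–chair fold (trans fusion, 5α-H, 10β-CH3), and C9 settles with the ester equatorial by enolisation; the absolute sense comes from the (2S,3S)-oxirane. The step needs oxirane cleavage at C4 and not at C3 and C- not O-alkylation of the enol: the first is secured by the tertiary character of C4 and concerted olefin participation, with a silyl ether that neither chelates tin nor captures C4, the second by the tin-chelated enol whose O-alkylation is reversible.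

Step 8
Reactants: 12 bicyclic β-keto ester
Product: 13 9α-hydroxy-8-oxo 9β-methyl ester
Conditions: dimethyldioxirane (acetone solution), Ni(acac)2 (cat.), CH2Cl2, 0 °C
Reagents that add atoms: dimethyldioxirane CC1(C)OO1
Why: Dioxirane α-hydroxylation of a β-keto ester (epoxidation of the C8=C9 enol and collapse of the epoxide, a Rubottom-type oxidation) should deliver oxygen to the α face, anti to the axial C20 methyl on the neighbouring C10, which sets the 9α-hydroxyl and leaves the ester β.

Step 9
Reactants: 13 α-hydroxy β-keto ester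
Product: 14 9α-hydroxy-8(17)-methylene ester
Conditions: Zn, CH2Br2, TiCl4, THF–CH2Cl2, 0 °C → rt
Reagents that add atoms: dibromomethane BrCBr
Why: Takai–Lombardo methylenation is non-basic and selective for ketones, so the hindered C8 carbonyl should become the exocyclic olefin without retro-Claisen cleavage or α-ketol rearrangement of the α-hydroxy β-keto ester and without touching the ester, and no stereocentre is formed.

Step 10
Reactants: 14 exocyclic olefin
Product: 15 9α-hydroxy-8α-methyl ester (8β-H)
Conditions: Mn(dpm)3 (cat.), PhSiH3, t-BuOOH, i-PrOH, rt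
Reagents that add atoms: none
Why: Manganese hydride hydrogen-atom-transfer hydrogenation (Mukaiyama-type radical hydrofunctionalisation) forms the tertiary C8 radical, which should accept hydrogen axially on the β face so that C17 ends equatorial (8α), the thermodynamic outcome that avoids a syn-diaxial clash with C20 and that heterogeneous hydrogenation from the open α face would not give.

Step 11
Reactants: 15 α-hydroxy ester
Product: 16 3β,9α,11-triol (18-silyl ether; 8α-CH3)
Conditions: LiAlH4, THF, 0 °C → reflux
Reagents that add atoms: none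
Why: Hydride reduction of the α-hydroxy ester with LiAlH4 gives the primary C11 alcohol, the adjacent alkoxide assisting delivery, while the silyl ether and all stereocentres are untouched.

Step 12
Reactants: 16 triol
Product: 18 9α,11-epoxide (spiro-oxirane with oxygen on the α face), via primary tosylate 17 (not isolated)
Conditions: TsCl, Et3N, Bu2SnO (cat.), CH2Cl2, rt; then DBU, rt
Reagents that add atoms: p-toluenesulfonyl chloride Cc1ccc(cc1)S(Cl)(=O)=O (atoms stay in intermediate 17 only)
Why: Tin-acetal-directed sulfonylation activates only the primary hydroxyl of the 1,2-diol, and base then closes the oxirane by intramolecular Williamson displacement (3-exo-tet) at C11, so the C9–O bond and hence the 9α configuration are retained.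

Step 13
Reactants: 18 9α,11-epoxide; 19 3-methylbut-3-en-1-ol
Product: 21 18-silyloxy-labd-13(16)-ene-3β,9α,15-triol, via isoprenol dianion 20 (not isolated)
Conditions: 19, n-BuLi, TMEDA, Et2O, 0 °C → rt; then 18, THF, −78 → 0 °C
Reagents that add atoms: none
Why: The dimetallated isoprenol is a symmetrical 2-substituted allyl anion, so SN2 opening of the oxirane at its unsubstituted carbon C11 can give only one regioisomer and forms the C11–C12 bond while releasing the 9α-hydroxyl; excess reagent absorbs the free 3-hydroxyl and no stereocentre is touched.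

Step 14
Reactants: 21 homoallylic alcohol
Product: 23 (13S)-9α,13-epoxy-18-silyloxy-labdane-3β,15,16-triol, via (13R)-13,16-epoxide 22 (not isolated)
Conditions: VO(OiPr)3 (cat.), C2-symmetric bishydroxamic acid ligand from trans-cyclohexane-1,2-diamine (cat., enantiomer for Re-face delivery at C13), cumene hydroperoxide, toluene, rt; then camphorsulfonic acid (cat.), CH2Cl2, 0 °C
Reagents that add atoms: cumene hydroperoxide CC(C)(OO)c1ccccc1
Why: Vanadium–bishydroxamic acid catalysed asymmetric epoxidation directed by the primary homoallylic hydroxyl should place oxygen on the Re face of C13 under catalyst control (C8 and C10 flank the future ether ring almost symmetrically, so the substrate exerts no useful bias), and acid then triggers 5-exo-tet opening of the oxirane by the 9α-hydroxyl at the tertiary carbon with inversion, which fixes the (13S) spiro centre.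

Step 15
Reactants: 23 spiro-ether triol
Product: 26 (13S)-3β-hydroxy-18-silyloxy-9α,13-epoxylabdan-15,16-olide, via hydroxy aldehyde 24 (not isolated), via lactol 25 (not isolated)
Conditions: Cu(MeCN)4OTf (cat.), 2,2′-bipyridine, TEMPO (cat.), N-methylimidazole, air, MeCN, rt
Reagents that add atoms: none
Why: Copper/nitroxyl aerobic oxidative lactonisation of the 1,4-diol oxidises the less hindered C15 carbinol in preference to the neopentyl C16 carbinol and leaves the secondary 3-hydroxyl alone, the aldehyde is trapped by O16 as the lactol and oxidised again, so the carbonyl ends at C15 and C13 is not touched.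

Step 16
Reactants: 26 silyl lactone
Product: 27 (13S)-3β,18-dihydroxy-9α,13-epoxylabdan-15,16-olide
Conditions: Bu4NF, AcOH, THF, rt
Reagents that add atoms: none
Why: Fluoride-mediated desilylation buffered with acetic acid removes the silyl group while avoiding enolisation of the lactone, which could open the β-alkoxy lactone by E1cB elimination and scramble C13.

Step 17
Reactants: 27 diol lactone
Product: 28 (13S)-3β,18-diacetoxy-9α,13-epoxylabdan-15,16-olide (CNP0117603.3)
Conditions: Ac2O, pyridine, DMAP (cat.), CH2Cl2, rt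
Reagents that add atoms: acetic anhydride CC(=O)OC(C)=O
Why: DMAP-catalysed acylation (Steglich-type nucleophilic catalysis) should acetylate the primary 18- and the hindered equatorial 3-hydroxyl in one operation under conditions too mild to epimerise C13.

**Compound list**

1 | geranyl acetate | CC(C)=CCC/C(C)=C/COC(C)=O | starting material
2 | (2E,6E)-8-hydroxy-3,7-dimethylocta-2,6-dien-1-yl acetate | OC/C(C)=C/CC/C(C)=C/COC(C)=O | intermediate
3 | (2E)-5-[(2S,3S)-3-(hydroxymethyl)-3-methyloxiran-2-yl]-3-methylpent-2-en-1-yl acetate | OC[C@]1(C)O[C@H]1CC/C(C)=C/COC(C)=O | intermediate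
4 | tert-butyl(chloro)diphenylsilane | CC(C)(C)[Si](Cl)(c1ccccc1)c1ccccc1 | starting material
5 | O-tert-butyldiphenylsilyl ether of 3 | CC(C)(C)[Si](c1ccccc1)(c1ccccc1)OC[C@]1(C)O[C@H]1CC/C(C)=C/COC(C)=O | intermediate
6 | (2E)-5-[(2S,3S)-3-(silyloxymethyl)-3-methyloxiran-2-yl]-3-methylpent-2-en-1-ol | CC(C)(C)[Si](c1ccccc1)(c1ccccc1)OC[C@]1(C)O[C@H]1CC/C(C)=C/CO | intermediate
7 | methanesulfonate of 6 | CC(C)(C)[Si](c1ccccc1)(c1ccccc1)OC[C@]1(C)O[C@H]1CC/C(C)=C/COS(C)(=O)=O | intermediate
8 | allylic bromide from 6 | CC(C)(C)[Si](c1ccccc1)(c1ccccc1)OC[C@]1(C)O[C@H]1CC/C(C)=C/CBr | intermediate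
9 | methyl acetoacetate | COC(=O)CC(C)=O | starting material
10 | methyl acetoacetate dianion (sodium lithium salt) | [Na+].[Li+].COC(=O)[CH-]C(=O)[CH2-] | intermediate
11 | methyl (6E)-9-[(2S,3S)-3-({[tert-butyl(diphenyl)silyl]oxy}methyl)-3-methyloxiran-2-yl]-7-methyl-3-oxonon-6-enoate | CC(C)(C)[Si](c1ccccc1)(c1ccccc1)OC[C@]1(C)O[C@H]1CC/C(C)=C/CCC(=O)CC(=O)OC | intermediate
12 | bicyclic β-keto ester: trans-decalin, 3β-OH, 4α-CH2OSi (C18), 4β-CH3, 5α-H, 10β-CH3, 8-oxo, 9β-CO2CH3 (9α-H) | CC(C)(C)[Si](c1ccccc1)(c1ccccc1)OC[C@]1(C)[C@@H](O)CC[C@@]2(C)[C@H]1CCC(=O)[C@@H]2C(=O)OC | intermediate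
13 | 9α-hydroxy derivative of 12 (9β-CO2CH3, 8-oxo) | CC(C)(C)[Si](c1ccccc1)(c1ccccc1)OC[C@]1(C)[C@@H](O)CC[C@@]2(C)[C@H]1CCC(=O)[C@]2(O)C(=O)OC | intermediate
14 | 9α-hydroxy-8(17)-methylene 9β-methyl ester | CC(C)(C)[Si](c1ccccc1)(c1ccccc1)OC[C@]1(C)[C@@H](O)CC[C@@]2(C)[C@H]1CCC(=C)[C@]2(O)C(=O)OC | intermediate
15 | 9α-hydroxy-8α-methyl (8β-H) 9β-methyl ester | CC(C)(C)[Si](c1ccccc1)(c1ccccc1)OC[C@]1(C)[C@@H](O)CC[C@@]2(C)[C@H]1CC[C@@H](C)[C@]2(O)C(=O)OC | intermediate
16 | 3β,9α,11-triol (C11 = CH2OH on C9β; 8α-CH3; 18-silyl ether) | CC(C)(C)[Si](c1ccccc1)(c1ccccc1)OC[C@]1(C)[C@@H](O)CC[C@@]2(C)[C@H]1CC[C@@H](C)[C@]2(O)CO | intermediate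
17 | 11-O-p-toluenesulfonate of 16 | CC(C)(C)[Si](c1ccccc1)(c1ccccc1)OC[C@]1(C)[C@@H](O)CC[C@@]2(C)[C@H]1CC[C@@H](C)[C@]2(O)COS(=O)(=O)c1ccc(C)cc1 | intermediate
18 | 9α,11-epoxide (spiro-oxirane at C9, oxygen α; 3β-OH; 18-silyl ether) | CC(C)(C)[Si](c1ccccc1)(c1ccccc1)OC[C@]1(C)[C@@H](O)CC[C@@]2(C)[C@H]1CC[C@@H](C)[C@]23CO3 | intermediate
19 | 3-methylbut-3-en-1-ol | C=C(C)CCO | starting material
20 | dilithio 3-methylbut-3-en-1-ol (2-(2-oxidoethyl)allyl dianion) | [Li+].[Li+].[CH2-]C(=C)CC[O-] | intermediate
21 | 18-silyloxy-labd-13(16)-ene-3β,9α,15-triol (8α-CH3) | CC(C)(C)[Si](c1ccccc1)(c1ccccc1)OC[C@]1(C)[C@@H](O)CC[C@@]2(C)[C@H]1CC[C@@H](C)[C@]2(O)CCC(=C)CCO | intermediate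
22 | (13R)-13,16-epoxide of 21 | CC(C)(C)[Si](c1ccccc1)(c1ccccc1)OC[C@]1(C)[C@@H](O)CC[C@@]2(C)[C@H]1CC[C@@H](C)[C@]2(O)CC[C@@]3(CCO)CO3 | intermediate
23 | (13S)-9α,13-epoxy-18-silyloxy-labdane-3β,15,16-triol | CC(C)(C)[Si](c1ccccc1)(c1ccccc1)OC[C@]1(C)[C@@H](O)CC[C@@]2(C)[C@H]1CC[C@@H](C)[C@]21CC[C@@](CO)(CCO)O1 | intermediate
24 | 15-aldehyde of 23 (16-OH free) | CC(C)(C)[Si](c1ccccc1)(c1ccccc1)OC[C@]1(C)[C@@H](O)CC[C@@]2(C)[C@H]1CC[C@@H](C)[C@]21CC[C@@](CO)(CC=O)O1 | intermediate
25 | 15,16-lactol (C15 epimers) | CC(C)(C)[Si](c1ccccc1)(c1ccccc1)OC[C@]1(C)[C@@H](O)CC[C@@]2(C)[C@H]1CC[C@@H](C)[C@]21CC[C@]2(COC(O)C2)O1 | intermediate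
26 | (13S)-3β-hydroxy-18-silyloxy-9α,13-epoxylabdan-15,16-olide | CC(C)(C)[Si](c1ccccc1)(c1ccccc1)OC[C@]1(C)[C@@H](O)CC[C@@]2(C)[C@H]1CC[C@@H](C)[C@]21CC[C@]2(COC(=O)C2)O1 | intermediate
27 | (13S)-3β,18-dihydroxy-9α,13-epoxylabdan-15,16-olide | OC[C@]1(C)[C@@H](O)CC[C@@]2(C)[C@H]1CC[C@@H](C)[C@]21CC[C@]2(COC(=O)C2)O1 | intermediate
28 | (13S)-3β,18-diacetoxy-9α,13-epoxylabdan-15,16-olide (CNP0117603.3) | CC(=O)OC[C@]1(C)[C@@H](OC(C)=O)CC[C@@]2(C)[C@H]1CC[C@@H](C)[C@]21CC[C@]2(COC(=O)C2)O1 | target

**Step count and risks**

Total step count: 17. Longest linear sequence: 17 steps (1 → 28).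

Steps most likely to fail:

1. Step 7. What may go wrong: ionisation of the oxirane at C3 instead of C4, capture of the activated oxirane by chloride, or termination after ring A, all favoured by the electron-withdrawing oxygen on C18. Fallback: make the same two bonds in a radical stage and a polar stage. Setting out from 11, Cp2TiCl (from Cp2TiCl2 and Mn, THF, rt) opens the oxirane homolytically to the tertiary C4 radical, whose formation does not depend on cation stability. 6-endo addition to C5 and β-hydride loss from the C10 organotitanium should give the monocyclic exo-methylene keto ester F1 (C4–C5 made, the larger CH2OSi group expected equatorial in the chair). In(OTf)3 (cat., toluene, 80 °C) then adds the β-keto ester in the Markovnikov sense to the C10=C20 olefin, forming C9–C10 through a chair with C9 equatorial on ring A, and the sequence comes back to the route at 12.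

2. Step 14. What may go wrong: loss of catalyst control at C13 (binding through the tertiary 9-hydroxyl instead of the primary one, or an unexpected sense of induction), or opening of the oxirane by O15. Fallback: replace catalyst control by a stereoconvergent sequence. Setting out from 21, hydroxyl-directed epoxidation with VO(acac)2 and t-BuOOH gives 22 together with its C13 epimer, the (13S)-epoxide F2. Acid cyclisation and the copper/TEMPO lactonisation of step 15 carry the pair through 23 and the (13R)-triol F3 to 26 and the (13R)-lactone F4, which are separated. F4 is recycled with DBU in warm toluene: E1cB opening to the 9α-hydroxy butenolide F5 and reversible oxa-Michael re-addition (5-exo-trig) regenerate the epimer pair, from which 26 is removed again. The fallback comes back to the route at 26.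

3. Step 9. What may go wrong: failure of the zinc–titanium methylene reagent to add to the C8 carbonyl beside the fully substituted C9, or Lewis acid-induced α-ketol rearrangement. Fallback: introduce C17 by cross-coupling and the 9α-oxygen by epoxidation, bypassing steps 8 to 11. Setting out from 12, NaH (1 equiv) and PhNTf2 give the enol triflate F6. Me2CuLi exchanges triflate for methyl to give the tetrasubstituted unsaturated ester F7. i-Bu2AlH reduces it to the allylic alcohol F8. mCPBA epoxidises the α face, anti to C20, to give the 8α,9α-epoxy alcohol F9. LiEt3BH then delivers hydride to C8 on the β face by trans-diaxial opening (Fürst–Plattner rule), which gives 8α-CH3 and the 9α-hydroxyl and comes back to the route at triol 16.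

Further compounds
F1 | step 7 | monocyclic keto ester: ring A with 3β-OH, 4α-CH2OSi, 4β-CH3, C10=C20 exocyclic methylene, C5 bearing the CH2CH2C(=O)CH2CO2CH3 chain | CC(C)(C)[Si](c1ccccc1)(c1ccccc1)OC[C@]1(C)[C@@H](O)CCC(=C)[C@H]1CCC(=O)CC(=O)OC
F2 | step 14 | (13S)-13,16-epoxide (C13 epimer of 22) | CC(C)(C)[Si](c1ccccc1)(c1ccccc1)OC[C@]1(C)[C@@H](O)CC[C@@]2(C)[C@H]1CC[C@@H](C)[C@]2(O)CC[C@]3(CCO)CO3
F3 | step 14 | (13R)-9α,13-epoxy-18-silyloxy-labdane-3β,15,16-triol (C13 epimer of 23) | CC(C)(C)[Si](c1ccccc1)(c1ccccc1)OC[C@]1(C)[C@@H](O)CC[C@@]2(C)[C@H]1CC[C@@H](C)[C@]21CC[C@](CO)(CCO)O1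
F4 | step 14 | (13R)-3β-hydroxy-18-silyloxy-9α,13-epoxylabdan-15,16-olide (C13 epimer of 26) | CC(C)(C)[Si](c1ccccc1)(c1ccccc1)OC[C@]1(C)[C@@H](O)CC[C@@]2(C)[C@H]1CC[C@@H](C)[C@]21CC[C@@]2(COC(=O)C2)O1
F5 | step 14 | 3β,9α-dihydroxy-18-silyloxy-labd-13-en-15,16-olide (ring-opened butenolide) | CC(C)(C)[Si](c1ccccc1)(c1ccccc1)OC[C@]1(C)[C@@H](O)CC[C@@]2(C)[C@H]1CC[C@@H](C)[C@]2(O)CCC1=CC(=O)OC1
F6 | step 9 | C8 enol triflate of 12 (C8=C9 olefin, 9-CO2CH3) | CC(C)(C)[Si](c1ccccc1)(c1ccccc1)OC[C@]1(C)[C@@H](O)CC[C@@]2(C)[C@H]1CCC(OS(=O)(=O)C(F)(F)F)=C2C(=O)OC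
F7 | step 9 | 8-methyl C8=C9 unsaturated methyl ester | CC(C)(C)[Si](c1ccccc1)(c1ccccc1)OC[C@]1(C)[C@@H](O)CC[C@@]2(C)[C@H]1CCC(C)=C2C(=O)OC
F8 | step 9 | 8-methyl C8=C9 allylic alcohol (C11 = CH2OH) | CC(C)(C)[Si](c1ccccc1)(c1ccccc1)OC[C@]1(C)[C@@H](O)CC[C@@]2(C)[C@H]1CCC(C)=C2CO
F9 | step 9 | 8α,9α-epoxy-11-ol (8β-CH3) | CC(C)(C)[Si](c1ccccc1)(c1ccccc1)OC[C@]1(C)[C@@H](O)CC[C@@]2(C)[C@H]1CC[C@@]3(C)O[C@@]23CO
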